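**Plan**
- Retrosynthesis: after the three phenols are masked as benzyl ethers, the C2–C3 and C3–C4 bonds on either side of the ketone are cut together, so that C3 is carbon monoxide.
- Enabling feature: the C3 carbonyl of the heptane chain lies between two unbranched CH2 carbons. C2 belongs to the C1–C2 tether of the syringyl ring and C4 to the C4–C7 tether of the catechol ring, so both coupling partners are primary alkyl groups.
- Further cuts: B–C2 (hydroboration of a styrene whose C1=C2 bond comes from syringaldehyde by methylenation) and aryl–C7 (arylmagnesium bromide plus 1-bromo-4-chlorobutane, then chloride-to-iodide exchange).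
- Forward: each arm is built in three steps on a purchased arene, the arms are joined through CO in one carbonylative coupling, and hydrogenolysis frees the phenols. No ring is formed at any stage.
- Stereochemistry: the target has no stereocentre and no C=C bond, so there is nothing to control.

Key step: step 7

Assumption: 9-BBN is drawn as its monomer and used as the commercial THF solution; borane 11 is handled under argon as a crude residue and is not purified.

**Route**

Step 1
Reactants: 1 syringaldehyde (4-hydroxy-3,5-dimethoxybenzaldehyde)
Product: 2 4-(benzyloxy)-3,5-dimethoxybenzaldehyde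
Conditions: BnBr (1.2 equiv), K2CO3, DMF, 60 °C
Reagents that add atoms: benzyl bromide, BrCc1ccccc1
Why: Williamson ether synthesis; the phenoxide, although flanked by two methoxy groups, should be alkylated cleanly by the unhindered benzylic bromide, and carbonate does not touch the non-enolisable aldehyde.

Step 2
Reactants: 2 4-(benzyloxy)-3,5-dimethoxybenzaldehyde
Product: 3 2-(benzyloxy)-5-ethenyl-1,3-dimethoxybenzene
Conditions: Ph3PCH3Br, KOtBu, THF, 0 °C to rt
Reagents that add atoms: methyltriphenylphosphonium bromide, C[P+](c1ccccc1)(c1ccccc1)c1ccccc1.[Br-]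
Why: Wittig methylenation of an aromatic aldehyde with the unstabilised ylide is dependable, and the benzyl and methyl ethers are inert to the ylide.

Step 3
Reactants: 4 4-bromocatechol (4-bromobenzene-1,2-diol)
Product: 5 1,2-bis(benzyloxy)-4-bromobenzene
Conditions: BnBr (2.4 equiv), K2CO3, DMF, N2, 60 °C
Reagents that add atoms: benzyl bromide, BrCc1ccccc1
Why: Double Williamson ether synthesis; both catechol oxygens should be benzylated with excess bromide, the aryl bromide is inert, and exclusion of air prevents oxidation of the catecholate.

Step 4
Reactants: 5 1,2-bis(benzyloxy)-4-bromobenzene; 6 1-bromo-4-chlorobutane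
Product: 8 4-(4-chlorobutyl)-1,2-bis(benzyloxy)benzene, via arylmagnesium bromide 7 (not isolated)
Conditions: Mg, I2 (cat.), THF, reflux; then added to 6 (1.5 equiv), Li2CuCl4 (3 mol%), THF, 0 °C to rt
Reagents that add atoms: none
Why: Kochi-type copper-catalysed coupling of a Grignard reagent with a primary alkyl halide; the organocopper species should displace the bromide of 6 much faster than its chloride, so the four-carbon chain is attached with a chloride handle, and benzyl ethers tolerate the Grignard reagent.

Step 5
Reactants: 8 4-(4-chlorobutyl)-1,2-bis(benzyloxy)benzene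
Product: 9 4-(4-iodobutyl)-1,2-bis(benzyloxy)benzene
Conditions: NaI (5 equiv), 2-butanone, reflux
Reagents that add atoms: sodium iodide, [Na+].[I-]
Why: Finkelstein halide exchange; SN2 displacement of the unhindered primary chloride by iodide is driven forward by precipitation of NaCl from the ketone solvent.

Step 6
Reactants: 3 2-(benzyloxy)-5-ethenyl-1,3-dimethoxybenzene; 10 9-borabicyclo[3.3.1]nonane (9-BBN)
Product: 11 B-[2-(4-benzyloxy-3,5-dimethoxyphenyl)ethyl]-9-borabicyclo[3.3.1]nonane
Conditions: 3 (1.05 equiv), 9-BBN (0.5 M in THF), 0 °C to rt; THF removed under argon, residue taken up in benzene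
Reagents that add atoms: none
Why: Anti-Markovnikov hydroboration of a terminal styrene; the bulky 9-BBN should place boron on the terminal carbon, the slight excess of alkene leaves no B–H behind, and ethers are inert.

Step 7
Reactants: 11 B-[2-(4-benzyloxy-3,5-dimethoxyphenyl)ethyl]-9-borabicyclo[3.3.1]nonane (1.3 equiv); 9 4-(4-iodobutyl)-1,2-bis(benzyloxy)benzene; 12 carbon monoxide
Product: 13 1-[4-(benzyloxy)-3,5-dimethoxyphenyl]-7-[3,4-bis(benzyloxy)phenyl]heptan-3-one
Conditions: CO (1 atm), Pd(PPh3)4 (5 mol%), K3PO4 (3 equiv), benzene, hν (tungsten lamp), rt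
Reagents that add atoms: none
Why: Light-excited zerovalent palladium should transfer one electron to iodide 9; the unhindered primary 4-arylbutyl radical then captures CO (forming C3–C4), and the acyl radical collapses with the monovalent palladium iodide to an acylpalladium iodide of divalent palladium. Phosphate turns borane 11 into a borate that passes its primary 2-arylethyl group, not one of the secondary ring B–C bonds, to palladium, and reductive elimination forms C2–C3 and returns zerovalent palladium. The closest known reaction type is the light-accelerated, palladium-catalysed carbonylative Suzuki–Miyaura coupling of primary iodoalkanes with B-alkyl-9-BBN reagents to unsymmetrical dialkyl ketones, and both partners here belong to that class. No ring closes and no stereocentre is created, so neither a mode of closure nor a controlling element is involved. The step needs carbonylation to outrun direct alkyl–alkyl coupling and β-hydride loss: the CO atmosphere intercepts the radical before it reaches the metal, an acyl ligand cannot β-eliminate, and the halide sits on the arylbutyl arm because a 2-arylethyl iodide would lose HI to a styrene under phosphate. Benzyl ethers, methyl ethers and the electron-rich arenes are spectators under these mild, room-temperature conditions.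

Step 8
Reactants: 13 1-[4-(benzyloxy)-3,5-dimethoxyphenyl]-7-[3,4-bis(benzyloxy)phenyl]heptan-3-one
Product: 14 7-(3,4-dihydroxyphenyl)-1-(4-hydroxy-3,5-dimethoxyphenyl)heptan-3-one
Conditions: H2 (1 atm), 10% Pd/C, EtOAc–EtOH, rt; filtered and concentrated under argon
Reagents that add atoms: none
Why: Catalytic hydrogenolysis of the three aryl benzyl ethers; an unconjugated dialkyl ketone and aryl methyl ethers should not be reduced at one atmosphere and room temperature, and the neutral medium spares the oxidation-prone catechol.

**Compound list**

1 | syringaldehyde (4-hydroxy-3,5-dimethoxybenzaldehyde) | COc1cc(C=O)cc(OC)c1O | starting material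
2 | 4-(benzyloxy)-3,5-dimethoxybenzaldehyde | COc1cc(C=O)cc(OC)c1OCc1ccccc1 | intermediate
3 | 2-(benzyloxy)-5-ethenyl-1,3-dimethoxybenzene | COc1cc(C=C)cc(OC)c1OCc1ccccc1 | intermediate
4 | 4-bromocatechol (4-bromobenzene-1,2-diol) | Oc1ccc(Br)cc1O | starting material
5 | 1,2-bis(benzyloxy)-4-bromobenzene | Brc1ccc(OCc2ccccc2)c(OCc2ccccc2)c1 | intermediate
6 | 1-bromo-4-chlorobutane | ClCCCCBr | starting material
7 | [3,4-bis(benzyloxy)phenyl]magnesium bromide | Br[Mg]c1ccc(OCc2ccccc2)c(OCc2ccccc2)c1 | intermediate
8 | 4-(4-chlorobutyl)-1,2-bis(benzyloxy)benzene | ClCCCCc1ccc(OCc2ccccc2)c(OCc2ccccc2)c1 | intermediate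
9 | 4-(4-iodobutyl)-1,2-bis(benzyloxy)benzene | ICCCCc1ccc(OCc2ccccc2)c(OCc2ccccc2)c1 | intermediate
10 | 9-borabicyclo[3.3.1]nonane (9-BBN) | B1C2CCCC1CCC2 | starting material
11 | B-[2-(4-benzyloxy-3,5-dimethoxyphenyl)ethyl]-9-borabicyclo[3.3.1]nonane | COc1cc(CCB2C3CCCC2CCC3)cc(OC)c1OCc1ccccc1 | intermediate
12 | carbon monoxide | [C-]#[O+] | starting material
13 | 1-[4-(benzyloxy)-3,5-dimethoxyphenyl]-7-[3,4-bis(benzyloxy)phenyl]heptan-3-one | COc1cc(CCC(=O)CCCCc2ccc(OCc3ccccc3)c(OCc3ccccc3)c2)cc(OC)c1OCc1ccccc1 | intermediate
14 | 7-(3,4-dihydroxyphenyl)-1-(4-hydroxy-3,5-dimethoxyphenyl)heptan-3-one | COc1cc(CCC(=O)CCCCc2ccc(O)c(O)c2)cc(OC)c1O | target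

**Step count**

Total steps: 8. Longest linear sequence: 5 steps (steps 3, 4, 5, 7, 8 from 4-bromocatechol; equally steps 1, 2, 6, 7, 8 from syringaldehyde).

**Steps most likely to fail, with fallbacks**

Step 7. The radical may couple with the borane-derived alkyl group without taking up CO, the iodide may be reduced or lose HI, or the 4-arylbutyl radical may attack its own arene before it meets CO. In that case the ketone would be made by acyl substitution instead, setting out from aldehyde 2 and chloride 8. Horner–Wadsworth–Emmons olefination of 2 with diethyl [2-(methoxy(methyl)amino)-2-oxoethyl]phosphonate (NaH, THF) should give (E)-3-[4-(benzyloxy)-3,5-dimethoxyphenyl]-N-methoxy-N-methylprop-2-enamide F1. Chloride 8 would be converted with Mg in THF into {4-[3,4-bis(benzyloxy)phenyl]butyl}magnesium chloride F2. Its addition to the Weinreb amide at low temperature should stop at the chelated tetrahedral adduct and give, on work-up, (E)-1-[4-(benzyloxy)-3,5-dimethoxyphenyl]-7-[3,4-bis(benzyloxy)phenyl]hept-1-en-3-one F3. Hydrogenation over 10% Pd/C would then saturate the C1–C2 double bond and cleave all three benzyl ethers in one operation, so this path comes back to the route at target 14.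

Step 4. Magnesium insertion into the electron-rich aryl bromide may be sluggish, and biaryl homocoupling or halogen–magnesium exchange with the dihalide may compete with substitution. The chain would then be attached by a B-alkyl Suzuki–Miyaura coupling, setting out from bromide 5 and 9-BBN 10. But-3-en-1-ol would be silylated (TBSCl, imidazole, CH2Cl2) to tert-butyl(but-3-en-1-yloxy)dimethylsilane F4 and hydroborated with 10 to B-[4-(tert-butyldimethylsilyloxy)butyl]-9-borabicyclo[3.3.1]nonane F5. Coupling with 5 (PdCl2(dppf), aqueous K3PO4, THF–DMF, 60 °C) should give tert-butyl{4-[3,4-bis(benzyloxy)phenyl]butoxy}dimethylsilane F6. Desilylation with TBAF in THF would give 4-[3,4-bis(benzyloxy)phenyl]butan-1-ol F7, and Appel-type iodination (I2, PPh3, imidazole, CH2Cl2) would deliver iodide 9, where the route is rejoined; chloride 8 and step 5 are bypassed.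

Step 8. Cleavage of the hindered benzyl ether between the two methoxy groups may stall, the ketone may be slowly reduced or ketalised on the catalyst, and the catechol may oxidise in air during filtration. The benzyl groups would then be removed without hydrogen or metal, by Lewis-acid cleavage with a cation scavenger: BCl3 and pentamethylbenzene in CH2Cl2 at −78 °C, quenched with methanol. This sets out from 13 and comes back at 14; the aryl methyl ethers and the ketone should survive at this temperature, and no new intermediate is formed.

**Further compounds**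

F1 | step 7 | (E)-3-[4-(benzyloxy)-3,5-dimethoxyphenyl]-N-methoxy-N-methylprop-2-enamide | CON(C)C(=O)/C=C/c1cc(OC)c(OCc2ccccc2)c(OC)c1
F2 | step 7 | {4-[3,4-bis(benzyloxy)phenyl]butyl}magnesium chloride | Cl[Mg]CCCCc1ccc(OCc2ccccc2)c(OCc2ccccc2)c1
F3 | step 7 | (E)-1-[4-(benzyloxy)-3,5-dimethoxyphenyl]-7-[3,4-bis(benzyloxy)phenyl]hept-1-en-3-one | COc1cc(/C=C/C(=O)CCCCc2ccc(OCc3ccccc3)c(OCc3ccccc3)c2)cc(OC)c1OCc1ccccc1
F4 | step 4 | tert-butyl(but-3-en-1-yloxy)dimethylsilane | C=CCCO[Si](C)(C)C(C)(C)C
F5 | step 4 | B-[4-(tert-butyldimethylsilyloxy)butyl]-9-borabicyclo[3.3.1]nonane | CC(C)(C)[Si](C)(C)OCCCCB1C2CCCC1CCC2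
F6 | step 4 | tert-butyl{4-[3,4-bis(benzyloxy)phenyl]butoxy}dimethylsilane | CC(C)(C)[Si](C)(C)OCCCCc1ccc(OCc2ccccc2)c(OCc2ccccc2)c1
F7 | step 4 | 4-[3,4-bis(benzyloxy)phenyl]butan-1-ol | OCCCCc1ccc(OCc2ccccc2)c(OCc2ccccc2)c1
F0 | step 8 | none | none
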